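**Retrosynthetic overview**
1. The C6–O ester is cut to the axial C6 alcohol 12 and TBS-protected p-coumaric acid 15; 12 comes from the trans-fused C6 ketone 11 by hydride delivery anti to the angular methyl C14.
2. 11 comes from the cis-fused β,γ-enone 8 by two corrections next to the ketone: C7 is re-set under thermodynamic control in the conjugated C4=C5 enone 9, and C5 by kinetic protonation of the C3=C4–C5=C6 dienolate.
3. Key disconnection C4–C5: ring A (C1–C5, C10) closes by gold(I) 6-endo-dig attack of enol-ether carbon C5 on alkyne carbon C4 of silyl enol ether 7, leaving C3=C4 with C15 already on C4.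
4. Feature used: ring B (C5–C10) with oxygen on C6, isopropyl on C7 and methyl C14 on C10 is the p-menthane skeleton of (R)-piperitone; its C5=C10 enone takes up C1–C4 plus C15 as a pent-3-ynyl copper reagent, and C7 relays its configuration to C10.
5. Ring order: ring B is bought, ring A is formed in step 4.

Key step: step 4

Remark: positions are given in eudesmane numbering (ring A = C1–C5, C10; ring B = C5–C10; C14 on C10, C15 on C4).
Assumption: (R)-(−)-piperitone of high enantiomeric purity is used. Because C7 is re-set in step 5, the enantiomeric purity of the product rests on C10 alone, so the minor C10 epimer from step 2 must be removed before step 5 (done at ketone 8).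

Step 1
Reactants: 1 pent-3-yn-1-ol
Product: 2 5-bromopent-2-yne
Conditions: CBr4, PPh3, CH2Cl2, 0 °C → rt
Reagents that add atoms: tetrabromomethane BrC(Br)(Br)Br
Why: Appel reaction of a primary alcohol (bromide displaces the alkoxyphosphonium group); the internal alkyne is inert and no stereocentre is involved.

Step 2
Reactants: 2 5-bromopent-2-yne; 3 (R)-(−)-piperitone
Product: 5 trimethyl{[(3S,6R)-3-methyl-3-(pent-3-yn-1-yl)-6-(propan-2-yl)cyclohex-1-en-1-yl]oxy}silane, via pent-3-yn-1-ylmagnesium bromide 4 (not isolated)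
Conditions: Mg, THF, rt; then 3, CuBr·SMe2 (10 mol %), TMSCl, HMPA, THF, −78 °C; Et3N, cold aq. NaHCO3
Reagents that add atoms: chlorotrimethylsilane C[Si](C)(C)Cl
Why: Copper-catalysed, chlorosilane-accelerated conjugate addition of a Grignard reagent with O-silylation of the enolate fixes the enol ether at C5=C6; axial attack on the half-chair with pseudo-equatorial isopropyl should place the chain cis to the isopropyl group and so set C10 (3S in 5).

Step 3
Reactants: 5 trimethylsilyl enol ether
Product: 7 tert-butyl(dimethyl){[(3S,6R)-3-methyl-3-(pent-3-yn-1-yl)-6-(propan-2-yl)cyclohex-1-en-1-yl]oxy}silane, via lithium enolate 6 (not isolated)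
Conditions: MeLi, THF, 0 °C → rt; then TBSOTf, −78 °C; Et3N, aq. NaHCO3
Reagents that add atoms: tert-butyldimethylsilyl trifluoromethanesulfonate CC(C)(C)[Si](C)(C)OS(=O)(=O)C(F)(F)F
Why: Silicon–lithium exchange with methyllithium gives the lithium enolate without loss of regiochemistry, and O-silylation gives the TBS enol ether, which should resist protodesilylation under cationic gold far better than the trimethylsilyl ether; no stereocentre is touched.

Step 4
Reactants: 7 TBS enol ether
Product: 8 (2R,4aR,8aS)-4a,8-dimethyl-2-(propan-2-yl)-3,4,4a,5,6,8a-hexahydronaphthalen-1(2H)-one (cis-fused 5,7-di-epi-eudesm-3-en-6-one)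
Conditions: [(tBuXPhos)Au(NCMe)]SbF6 (5 mol %), acetone, H2O (2 equiv), rt; chromatography removes the ketone derived from the C10 epimer of 7
Reagents that add atoms: none
Why: The cationic gold(I) complex activates the C3≡C4 alkyne and C5 of the silyl enol ether attacks C4 anti to gold, giving a C3 vinyl-gold silyloxocarbenium ion that loses silicon to water and is protodeaurated at C3, which leaves the C6 ketone and the C3=C4 olefin with C15 on C4. The closest known reaction type is the gold(I)-catalysed Conia-ene-type carbocyclisation of silyl enol ethers onto alkynes in its 6-endo mode with bulky biarylphosphine ligands. Ring A (C1–C5, C10) closes 6-endo-dig. The new stereocentre C5 is controlled by C10: the three-carbon tether can reach C5 only on the face that carries C1, so the fusion is cis (H5 cis to C14, 8aS). The step needs 6-endo attack at C4 instead of 5-exo attack at C3; the methyl cap removes the Markovnikov bias of a terminal alkyne, the bulky ligand disfavours the exo transition state, and step 2 has fixed the nucleophilic carbon at C5. C7 and C10 are not touched.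

Step 5
Reactants: 8 cis-fused β,γ-enone
Product: 9 (2S,4aR)-4a,8-dimethyl-2-(propan-2-yl)-3,4,4a,5,6,7-hexahydronaphthalen-1(2H)-one ((7S,10R)-eudesm-4-en-6-one)
Conditions: NaOMe (0.5 equiv), MeOH, 50 °C; the C7 epimers are separated and the minor one is returned to the same conditions
Reagents that add atoms: none
Why: Base-mediated enolisation moves C3=C4 into conjugation (β,γ → α,β-enone isomerisation, which erases C5) and epimerises C7 through the C6=C7 enolate under thermodynamic control, which should favour the pseudo-equatorial isopropyl group cis to C14 (7S).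

Step 6
Reactants: 9 conjugated enone
Product: 11 (2S,4aR,8aR)-4a,8-dimethyl-2-(propan-2-yl)-3,4,4a,5,6,8a-hexahydronaphthalen-1(2H)-one (trans-fused eudesm-3-en-6-one), via potassium dienolate 10 (not isolated)
Conditions: KOt-Bu (4 equiv), THF–t-BuOH (10:1), −20 → 0 °C; inverse quench into AcOH–THF, −78 °C; 11 is used without chromatography
Reagents that add atoms: none
Why: Deconjugative protonation: γ-deprotonation at C3 gives the extended dienolate (C3=C4–C5=C6–O−), in which C7 is no longer acidic, and kinetic α-protonation at C5 occurs anti to C14, which stands perpendicular to the dienolate plane on C10 and blocks its own face, so the trans-fused β,γ-enone (5R) should result.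

Step 7
Reactants: 11 trans-fused β,γ-enone
Product: 12 (1R,2S,4aR,8aR)-4a,8-dimethyl-2-(propan-2-yl)-1,2,3,4,4a,5,6,8a-octahydronaphthalen-1-ol (axial C6 alcohol, OH cis to C14)
Conditions: L-Selectride, THF, −78 → 0 °C; then NaOH, H2O2
Reagents that add atoms: none
Why: Hindered-hydride reduction; the reagent approaches C6 equatorially from the face opposite the syn-axial C14 methyl and should give the axial alcohol cis to C14 (6R).

Step 8
Reactants: 13 p-coumaric acid
Product: 15 (2E)-3-{4-[(tert-butyldimethylsilyl)oxy]phenyl}prop-2-enoic acid, via silyl ester 14 (not isolated)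
Conditions: TBSCl (2.3 equiv), imidazole, DMF, rt; then AcOH–THF–H2O, rt
Reagents that add atoms: tert-butyldimethylsilyl chloride CC(C)(C)[Si](C)(C)Cl
Why: Silylation of phenol and acid followed by selective hydrolysis of the labile silyl ester (the aryl silyl ether survives dilute acetic acid); the E olefin is untouched.

Step 9
Reactants: 12 axial alcohol; 15 silyl-protected p-coumaric acid
Product: 17 (1R,2S,4aR,8aR)-4a,8-dimethyl-2-(propan-2-yl)-1,2,3,4,4a,5,6,8a-octahydronaphthalen-1-yl (2E)-3-{4-[(tert-butyldimethylsilyl)oxy]phenyl}prop-2-enoate, via mixed anhydride 16 (not isolated)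
Conditions: 15, 2,4,6-trichlorobenzoyl chloride, Et3N, toluene, rt; then 12, DMAP (2 equiv), toluene, rt → 60 °C
Reagents that add atoms: none
Why: Yamaguchi esterification; DMAP transfers the cinnamoyl group of the mixed anhydride to the hindered axial alcohol with retention at C6 and without touching the E olefin or the silyl ether.

Step 10
Reactants: 17 silyl-protected ester
Product: 18 (1R,2S,4aR,8aR)-4a,8-dimethyl-2-(propan-2-yl)-1,2,3,4,4a,5,6,8a-octahydronaphthalen-1-yl (2E)-3-(4-hydroxyphenyl)prop-2-enoate
Conditions: TBAF (1.1 equiv), AcOH (1.2 equiv), THF, 0 °C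
Reagents that add atoms: none
Why: Fluoride cleaves the aryl silyl ether; acetic acid buffers the phenoxide so that the ester, the E olefin and the four stereocentres stay untouched.

**Compound list**
1 | pent-3-yn-1-ol | CC#CCCO | starting material
2 | 5-bromopent-2-yne | CC#CCCBr | intermediate
3 | (R)-(−)-piperitone, (6R)-3-methyl-6-(propan-2-yl)cyclohex-2-en-1-one | CC1=CC(=O)[C@@H](C(C)C)CC1 | starting material
4 | pent-3-yn-1-ylmagnesium bromide | CC#CCC[Mg]Br | intermediate
5 | trimethyl{[(3S,6R)-3-methyl-3-(pent-3-yn-1-yl)-6-(propan-2-yl)cyclohex-1-en-1-yl]oxy}silane (chain cis to isopropyl) | CC#CCC[C@]1(C)CC[C@H](C(C)C)C(O[Si](C)(C)C)=C1 | intermediate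
6 | lithium (3S,6R)-3-methyl-3-(pent-3-yn-1-yl)-6-(propan-2-yl)cyclohex-1-en-1-olate | CC#CCC[C@]1(C)CC[C@H](C(C)C)C(O[Li])=C1 | intermediate
7 | tert-butyl(dimethyl){[(3S,6R)-3-methyl-3-(pent-3-yn-1-yl)-6-(propan-2-yl)cyclohex-1-en-1-yl]oxy}silane | CC#CCC[C@]1(C)CC[C@H](C(C)C)C(O[Si](C)(C)C(C)(C)C)=C1 | intermediate
8 | (2R,4aR,8aS)-4a,8-dimethyl-2-(propan-2-yl)-3,4,4a,5,6,8a-hexahydronaphthalen-1(2H)-one (cis-fused; isopropyl trans to C14) | CC1=CCC[C@]2(C)CC[C@H](C(C)C)C(=O)[C@H]12 | intermediate
9 | (2S,4aR)-4a,8-dimethyl-2-(propan-2-yl)-3,4,4a,5,6,7-hexahydronaphthalen-1(2H)-one (isopropyl cis to C14) | CC1=C2C(=O)[C@H](C(C)C)CC[C@@]2(C)CCC1 | intermediate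
10 | potassium (2S,4aR)-4a,8-dimethyl-2-(propan-2-yl)-2,3,4,4a,5,6-hexahydronaphthalen-1-olate | CC1=CCC[C@]2(C)CC[C@@H](C(C)C)C(O[K])=C12 | intermediate
11 | (2S,4aR,8aR)-4a,8-dimethyl-2-(propan-2-yl)-3,4,4a,5,6,8a-hexahydronaphthalen-1(2H)-one (trans-fused) | CC1=CCC[C@]2(C)CC[C@@H](C(C)C)C(=O)[C@@H]12 | intermediate
12 | (1R,2S,4aR,8aR)-4a,8-dimethyl-2-(propan-2-yl)-1,2,3,4,4a,5,6,8a-octahydronaphthalen-1-ol | CC1=CCC[C@]2(C)CC[C@@H](C(C)C)[C@@H](O)[C@@H]12 | intermediate
13 | p-coumaric acid, (2E)-3-(4-hydroxyphenyl)prop-2-enoic acid | O=C(O)/C=C/c1ccc(O)cc1 | starting material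
14 | tert-butyldimethylsilyl (2E)-3-{4-[(tert-butyldimethylsilyl)oxy]phenyl}prop-2-enoate | CC(C)(C)[Si](C)(C)OC(=O)/C=C/c1ccc(O[Si](C)(C)C(C)(C)C)cc1 | intermediate
15 | (2E)-3-{4-[(tert-butyldimethylsilyl)oxy]phenyl}prop-2-enoic acid | CC(C)(C)[Si](C)(C)Oc1ccc(/C=C/C(=O)O)cc1 | intermediate
16 | (2E)-3-{4-[(tert-butyldimethylsilyl)oxy]phenyl}prop-2-enoic 2,4,6-trichlorobenzoic anhydride | CC(C)(C)[Si](C)(C)Oc1ccc(/C=C/C(=O)OC(=O)c2c(Cl)cc(Cl)cc2Cl)cc1 | intermediate
17 | (1R,2S,4aR,8aR)-4a,8-dimethyl-2-(propan-2-yl)-1,2,3,4,4a,5,6,8a-octahydronaphthalen-1-yl (2E)-3-{4-[(tert-butyldimethylsilyl)oxy]phenyl}prop-2-enoate | CC1=CCC[C@]2(C)CC[C@@H](C(C)C)[C@@H](OC(=O)/C=C/c3ccc(O[Si](C)(C)C(C)(C)C)cc3)[C@@H]12 | intermediate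
18 | (1R,2S,4aR,8aR)-4a,8-dimethyl-2-(propan-2-yl)-1,2,3,4,4a,5,6,8a-octahydronaphthalen-1-yl (2E)-3-(4-hydroxyphenyl)prop-2-enoate | CC1=CCC[C@]2(C)CC[C@@H](C(C)C)[C@@H](OC(=O)/C=C/c3ccc(O)cc3)[C@@H]12 | target

Total step count: 10. Longest linear sequence: 9 steps (steps 1–7, 9, 10).

**Steps most likely to fail**

1. Step 4. The closure may run in the 5-exo mode (attack of C5 on C3, giving a hydrindanone with an exocyclic ethylidene group), or the enol ether may be protodesilylated before the C–C bond forms. The fallback sets out from 3 and returns at 9 by a Robinson-type aldol closure of the same C4–C5 bond. Piperitone 3 is treated under the copper/TMSCl conditions of step 2 with [3-(2-methyl-1,3-dioxolan-2-yl)propyl]magnesium chloride F1, made from commercial 2-(3-chloropropyl)-2-methyl-1,3-dioxolane and magnesium. This should give trimethyl{[(3R,6R)-3-methyl-3-[3-(2-methyl-1,3-dioxolan-2-yl)propyl]-6-(propan-2-yl)cyclohex-1-en-1-yl]oxy}silane F2. Mild aqueous acid (PPTS, wet acetone) removes the silyl group and the ketal to give (2R,5R)-5-methyl-5-(4-oxopentyl)-2-(propan-2-yl)cyclohexan-1-one F3, whose C10 epimers are separated before any base is used. KOH in MeOH then condenses C5 onto the C4 ketone, dehydrates and equilibrates C7, giving enone 9.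

2. Step 6. Protonation may occur at C3 instead of C5, the β,γ-enone may reconjugate during work-up, and proton exchange at C7 may take place before the dienolate is fully formed. The fallback sets out from 9 and returns at 12 without isolating 11. Isopropenyl acetate and TsOH at reflux should give the dienol acetate (2S,4aR)-4a,8-dimethyl-2-(propan-2-yl)-2,3,4,4a,5,6-hexahydronaphthalen-1-yl acetate F4. NaBH4 in aqueous EtOH–THF at 0 °C cleaves the acetate, the liberated dienolate is protonated at C5 anti to C14 by the solvent, and the β,γ-enone is reduced in the same flask from the face opposite C14 to give alcohol 12. Any C7 epimer is removed at 12 and can be returned to step 5 after oxidation.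

3. Step 2. Facial selectivity of the conjugate addition may be low, and incomplete removal of the C10 epimer would surface as the enantiomer after step 5. The fallback sets out from 5 and returns at 7, moving the separation to a ketone and forming the enol ether by kinetic deprotonation. The crude enol ether 5 is hydrolysed under non-epimerising conditions (0.5 M HCl, THF, 0 °C) to (2R,5S)-5-methyl-5-(pent-3-yn-1-yl)-2-(propan-2-yl)cyclohexan-1-one F5. The cis and trans ketones are separated by HPLC before C7 can equilibrate. LDA (THF, −78 °C) then removes a proton from the C5 methylene in preference to the isopropyl-bearing C7, and TBSOTf gives 7 via lithium enolate 6.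

**Further compounds**
F1 | step 4 | [3-(2-methyl-1,3-dioxolan-2-yl)propyl]magnesium chloride | CC1(CCC[Mg]Cl)OCCO1
F2 | step 4 | trimethyl{[(3R,6R)-3-methyl-3-[3-(2-methyl-1,3-dioxolan-2-yl)propyl]-6-(propan-2-yl)cyclohex-1-en-1-yl]oxy}silane | CC1(CCC[C@]2(C)CC[C@H](C(C)C)C(O[Si](C)(C)C)=C2)OCCO1
F3 | step 4 | (2R,5R)-5-methyl-5-(4-oxopentyl)-2-(propan-2-yl)cyclohexan-1-one | CC(=O)CCC[C@]1(C)CC[C@H](C(C)C)C(=O)C1
F4 | step 6 | (2S,4aR)-4a,8-dimethyl-2-(propan-2-yl)-2,3,4,4a,5,6-hexahydronaphthalen-1-yl acetate | CC1=CCC[C@]2(C)CC[C@@H](C(C)C)C(OC(C)=O)=C12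
F5 | step 2 | (2R,5S)-5-methyl-5-(pent-3-yn-1-yl)-2-(propan-2-yl)cyclohexan-1-one | CC#CCC[C@]1(C)CC[C@H](C(C)C)C(=O)C1
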